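**Plan**
1. Retrosynthesis: the senecioate acyl–O bond is cut last, and the C≡C bond on ring B is traced back to an aryl ketone (alkyne = ketone minus water).
2. Ring B (the alkynyl thiophene) is then cut at both C–S bonds and at the C–C bond between its chain-bearing carbon and the neighbouring CH. This gives a ring A β-chlorovinyl aldehyde, sulfide, and a bromomethyl ketone that already holds the four chain carbons and the 3-methylbutanoate.
3. Feature used: the sp carbon on ring B is a dehydrated acyl carbon, and the ring B carbon bonded to ring A is the former carbonyl carbon of an acetyl group on ring A. Ring B can therefore be grown as a 2-acylthiophene and the inter-ring bond needs no coupling.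
4. Forward: ring A is bought as thiophen-2-ylmethanol, then silylated, acetylated at C5 and chloroformylated. The bromoketone arm comes in two steps from 5-hydroxypentan-2-one. Ring B is closed by the three-component annulation, followed by ketone-to-alkyne conversion, desilylation and senecioate formation.
5. Stereochemistry: the target has no stereocentre and no stereogenic double bond. The Z geometry of the chloroenal comes from the chloroformylation and is erased when ring B aromatises.

Key step: step 6

Remark: sodium sulfide is used as its nonahydrate, and the hydroxymethyl group of ring A is carried as its tert-butyldiphenylsilyl ether from step 1 to step 8.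

Step 1
Reactants: 1 thiophen-2-ylmethanol
Product: 2 tert-butyl(diphenyl)(thiophen-2-ylmethoxy)silane
Conditions: tert-butyl(chloro)diphenylsilane, imidazole, DMF, 0 °C to rt
Reagents that add atoms: tert-butyl(chloro)diphenylsilane, CC(C)(C)[Si](Cl)(c1ccccc1)c1ccccc1
Why: Imidazole-promoted silylation of a primary alcohol; this bulky silyl ether is chosen because it should withstand n-BuLi, the acidic chloroiminium reagent of step 3 and the sulfide and carbonate of step 6.

Step 2
Reactants: 2 tert-butyl(diphenyl)(thiophen-2-ylmethoxy)silane
Product: 5 1-[5-[(tert-butyldiphenylsilyl)oxymethyl]thiophen-2-yl]ethan-1-one, via [5-[(tert-butyldiphenylsilyl)oxymethyl]thiophen-2-yl]lithium 3 (not isolated), via lithium hemiaminal alkoxide adduct 4 (not isolated)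
Conditions: n-BuLi, THF, −78 °C; then MeC(O)N(OMe)Me, −78 to 0 °C; then H2O
Reagents that add atoms: N-methoxy-N-methylacetamide, CC(=O)N(C)OC
Why: The free position next to sulfur is the most acidic C–H of a 2-substituted thiophene, so n-BuLi metalates C5, and the Weinreb ketone synthesis stops at the ketone because the chelated adduct 4 collapses only on aqueous quench.

Step 3
Reactants: 5 1-[5-[(tert-butyldiphenylsilyl)oxymethyl]thiophen-2-yl]ethan-1-one
Product: 7 (Z)-3-[5-[(tert-butyldiphenylsilyl)oxymethyl]thiophen-2-yl]-3-chloroprop-2-enal, via chlorovinyl iminium salt 6 (not isolated)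
Conditions: POCl3, DMF, 0 to 50 °C; then aq. NaOAc, 0 °C
Reagents that add atoms: N,N-dimethylformamide, CN(C)C=O; phosphoryl chloride, O=P(Cl)(Cl)Cl; water, O
Why: Vilsmeier–Haack–Arnold chloroformylation of an aryl methyl ketone: the chloroiminium reagent formylates the methyl carbon and exchanges the carbonyl oxygen for chlorine, and hydrolysis of iminium salt 6 should give the β-chloroenal with chlorine cis to the formyl group (Z), while the deactivated ring and the hindered silyl ether are expected to be left alone.

Step 4
Reactants: 8 5-hydroxypentan-2-one; 9 3-methylbutanoyl chloride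
Product: 10 4-oxopentyl 3-methylbutanoate
Conditions: pyridine, cat. 4-(dimethylamino)pyridine, CH2Cl2, 0 °C to rt
Reagents that add atoms: 3-methylbutanoyl chloride (9), CC(C)CC(Cl)=O
Why: Standard acylation of a primary alcohol with an acid chloride; the hydroxy ketone reacts through its open-chain form, and acylation drains the equilibrium with the cyclic hemiketal.

Step 5
Reactants: 10 4-oxopentyl 3-methylbutanoate
Product: 12 5-bromo-4-oxopentyl 3-methylbutanoate, via bromo dimethyl ketal 11 (not isolated)
Conditions: Br2 (1.0 equiv), MeOH, −10 to 10 °C; then H2O, rt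
Reagents that add atoms: bromine, BrBr
Why: Bromination of a methyl ketone in methanol goes through the dimethyl ketal and its less substituted methyl enol ether, so bromine should enter mainly at the methyl group, and the water added at the end hydrolyses bromo ketal 11 to the bromomethyl ketone.

Step 6
Reactants: 7 (Z)-3-[5-[(tert-butyldiphenylsilyl)oxymethyl]thiophen-2-yl]-3-chloroprop-2-enal; 13 sodium sulfide (as Na2S·9H2O); 12 5-bromo-4-oxopentyl 3-methylbutanoate
Product: 16 4-oxo-4-[5'-[(tert-butyldiphenylsilyl)oxymethyl]-2,2'-bithiophen-5-yl]butyl 3-methylbutanoate, via sodium vinylthiolate 14 (not isolated), via keto sulfide 15 (not isolated)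
Conditions: Na2S·9H2O, DMF, rt; then 12, rt; then K2CO3, 50 °C
Reagents that add atoms: sodium sulfide (13), [Na+].[Na+].[S-2]
Why: Sulfide adds to the β-carbon of chloroenal 7 and expels chloride (addition–elimination) to give (Z)-vinyl thiolate 14, which is S-alkylated by bromoketone 12 to keto sulfide 15; K2CO3 then deprotonates the CH2 between sulfur and the ketone, the carbanion adds to the aldehyde, and loss of water gives the aromatic thiophene. The closest known reaction is the Fiesselmann-type one-pot thiophene synthesis from β-chlorovinyl aldehydes, Na2S·9H2O and α-halo ketones, which is established for 3-aryl-3-chloroacroleins and halomethyl ketones. Ring B closes by a 5-(enolexo)-exo-trig aldol addition once the two C–S bonds (one by vinylic substitution, one by SN2) are in place. No stereocentre is formed, and the Z geometry of 7, which holds sulfur cis to the formyl group, is consumed in the aromatisation. Regiochemistry cannot stray, because sulfur can only land on the carbon that carried chlorine (the one bonded to ring A) and only the one CH2 between sulfur and the keto group can reach the aldehyde in a five-membered closure, so only the 2,5-disubstituted ring should form. Chemoselectivity is secured by adding 12 only after the sulfide has been consumed, so that the soft thiolate is the only strong nucleophile meeting the bromide and the 3-methylbutanoate sees nothing stronger than carbonate.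

Step 7
Reactants: 16 4-oxo-4-[5'-[(tert-butyldiphenylsilyl)oxymethyl]-2,2'-bithiophen-5-yl]butyl 3-methylbutanoate
Product: 18 4-[5'-[(tert-butyldiphenylsilyl)oxymethyl]-2,2'-bithiophen-5-yl]but-3-yn-1-yl 3-methylbutanoate, via (Z)-enol nonaflate 17 (not isolated)
Conditions: C4F9SO2F, phosphazene base P2-Et [EtN=P(NMe2)2–N=P(NMe2)3], DMF, −20 °C to rt
Reagents that add atoms: none
Why: One-pot enol nonaflate formation and E2 elimination (phosphazene-mediated ketone-to-alkyne conversion): the aryl ketone can enolise in one direction only, the (Z)-enol nonaflate 17 has its vinylic hydrogen anti to the sulfonate, and the non-nucleophilic base should remove it to give the alkyne without attacking the ester, the reaction being kept cold and short to spare the silyl ether from the fluoride by-product.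

Step 8
Reactants: 18 4-[5'-[(tert-butyldiphenylsilyl)oxymethyl]-2,2'-bithiophen-5-yl]but-3-yn-1-yl 3-methylbutanoate
Product: 19 4-[5'-(hydroxymethyl)-2,2'-bithiophen-5-yl]but-3-yn-1-yl 3-methylbutanoate
Conditions: Bu4NF, AcOH, THF, 0 °C to rt
Reagents that add atoms: none
Why: Fluoride desilylation driven by the strong Si–F bond, buffered with acetic acid so that the 3-methylbutanoate and the base-sensitive homopropargylic position are not exposed to alkoxide or free fluoride base.

Step 9
Reactants: 19 4-[5'-(hydroxymethyl)-2,2'-bithiophen-5-yl]but-3-yn-1-yl 3-methylbutanoate; 20 3-methylbut-2-enoic acid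
Product: 21 [5'-[4-(3-methylbutanoyloxy)but-1-yn-1-yl]-2,2'-bithiophen-5-yl]methyl 3-methylbut-2-enoate (CNP0114739.0)
Conditions: N,N'-dicyclohexylcarbodiimide, cat. 4-(dimethylamino)pyridine, CH2Cl2, 0 °C to rt
Reagents that add atoms: 3-methylbut-2-enoic acid (20), CC(C)=CC(=O)O
Why: Steglich esterification of a primary heteroarylmethyl alcohol; carbodiimide activation with acyl transfer avoids the acid chloride and tertiary amine combination that can deconjugate this enoate through a vinylketene.

**Compound list**
1 | thiophen-2-ylmethanol | OCc1cccs1 | starting material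
2 | tert-butyl(diphenyl)(thiophen-2-ylmethoxy)silane | CC(C)(C)[Si](OCc1cccs1)(c1ccccc1)c1ccccc1 | intermediate
3 | [5-[(tert-butyldiphenylsilyl)oxymethyl]thiophen-2-yl]lithium (not isolated) | [Li]c1ccc(CO[Si](c2ccccc2)(c2ccccc2)C(C)(C)C)s1 | intermediate
4 | lithium 1-[5-[(tert-butyldiphenylsilyl)oxymethyl]thiophen-2-yl]-1-[methoxy(methyl)amino]ethan-1-olate (racemic, not isolated) | [Li+].CC([O-])(N(C)OC)c1ccc(CO[Si](c2ccccc2)(c2ccccc2)C(C)(C)C)s1 | intermediate
5 | 1-[5-[(tert-butyldiphenylsilyl)oxymethyl]thiophen-2-yl]ethan-1-one | CC(=O)c1ccc(CO[Si](c2ccccc2)(c2ccccc2)C(C)(C)C)s1 | intermediate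
6 | (Z)-N-[3-chloro-3-[5-[(tert-butyldiphenylsilyl)oxymethyl]thiophen-2-yl]prop-2-en-1-ylidene]-N-methylmethanaminium dichlorophosphate (not isolated) | C[N+](C)=C/C=C(\Cl)c1ccc(CO[Si](c2ccccc2)(c2ccccc2)C(C)(C)C)s1.[O-]P(=O)(Cl)Cl | intermediate
7 | (Z)-3-[5-[(tert-butyldiphenylsilyl)oxymethyl]thiophen-2-yl]-3-chloroprop-2-enal | O=C/C=C(\Cl)c1ccc(CO[Si](c2ccccc2)(c2ccccc2)C(C)(C)C)s1 | intermediate
8 | 5-hydroxypentan-2-one | CC(=O)CCCO | starting material
9 | 3-methylbutanoyl chloride | CC(C)CC(Cl)=O | starting material
10 | 4-oxopentyl 3-methylbutanoate | CC(C)CC(=O)OCCCC(C)=O | intermediate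
11 | 5-bromo-4,4-dimethoxypentyl 3-methylbutanoate (not isolated) | CC(C)CC(=O)OCCCC(CBr)(OC)OC | intermediate
12 | 5-bromo-4-oxopentyl 3-methylbutanoate | CC(C)CC(=O)OCCCC(=O)CBr | intermediate
13 | sodium sulfide (used as the nonahydrate) | [Na+].[Na+].[S-2] | starting material
14 | sodium (Z)-1-[5-[(tert-butyldiphenylsilyl)oxymethyl]thiophen-2-yl]-3-oxoprop-1-ene-1-thiolate (not isolated) | [Na+].O=C/C=C(\[S-])c1ccc(CO[Si](c2ccccc2)(c2ccccc2)C(C)(C)C)s1 | intermediate
15 | 5-[[(Z)-1-[5-[(tert-butyldiphenylsilyl)oxymethyl]thiophen-2-yl]-3-oxoprop-1-en-1-yl]sulfanyl]-4-oxopentyl 3-methylbutanoate (not isolated) | O=C/C=C(\SCC(=O)CCCOC(=O)CC(C)C)c1ccc(CO[Si](c2ccccc2)(c2ccccc2)C(C)(C)C)s1 | intermediate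
16 | 4-oxo-4-[5'-[(tert-butyldiphenylsilyl)oxymethyl]-2,2'-bithiophen-5-yl]butyl 3-methylbutanoate | CC(C)CC(=O)OCCCC(=O)c1ccc(-c2ccc(CO[Si](c3ccccc3)(c3ccccc3)C(C)(C)C)s2)s1 | intermediate
17 | (Z)-4-[5'-[(tert-butyldiphenylsilyl)oxymethyl]-2,2'-bithiophen-5-yl]-4-(nonafluorobutanesulfonyloxy)but-3-en-1-yl 3-methylbutanoate (not isolated) | CC(C)CC(=O)OCC/C=C(\OS(=O)(=O)C(F)(F)C(F)(F)C(F)(F)C(F)(F)F)c1ccc(-c2ccc(CO[Si](c3ccccc3)(c3ccccc3)C(C)(C)C)s2)s1 | intermediate
18 | 4-[5'-[(tert-butyldiphenylsilyl)oxymethyl]-2,2'-bithiophen-5-yl]but-3-yn-1-yl 3-methylbutanoate | CC(C)CC(=O)OCCC#Cc1ccc(-c2ccc(CO[Si](c3ccccc3)(c3ccccc3)C(C)(C)C)s2)s1 | intermediate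
19 | 4-[5'-(hydroxymethyl)-2,2'-bithiophen-5-yl]but-3-yn-1-yl 3-methylbutanoate | CC(C)CC(=O)OCCC#Cc1ccc(-c2ccc(CO)s2)s1 | intermediate
20 | 3-methylbut-2-enoic acid | CC(C)=CC(=O)O | starting material
21 | [5'-[4-(3-methylbutanoyloxy)but-1-yn-1-yl]-2,2'-bithiophen-5-yl]methyl 3-methylbut-2-enoate | CC(C)=CC(=O)OCc1ccc(-c2ccc(C#CCCOC(=O)CC(C)C)s2)s1 | target

**Step count**
Total: 9 steps. Longest linear sequence: 7 steps (steps 1, 2, 3, 6, 7, 8, 9 from thiophen-2-ylmethanol); the bromoketone arm (steps 4 and 5) joins at step 6.

**Steps most likely to fail**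

Step 7 (ketone to alkyne). Three processes could go wrong. The fluoride released on nonaflation may cleave the silyl ether, after which the freed alcohol would be sulfonylated. The strong base may isomerise the new alkyne toward the allene or eliminate the homopropargylic 3-methylbutanoate. The reaction may also stall at the enol nonaflate. The fallback is neutral and fluoride-free and sets out from 16. Semicarbazide hydrochloride and NaOAc in ethanol should give the semicarbazone F1. SeO2 in acetic acid and dioxane should close it to the 1,2,3-selenadiazole F2. Heating F2 to about 170 °C in an inert high-boiling solvent should extrude dinitrogen and selenium and give the alkyne, rejoining the route at 18.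

Step 6 (three-component annulation). The bromoketone may be alkylated twice by sulfide to a symmetric bis(oxoalkyl) sulfide. Hydroxide from the hydrated sulfide may saponify the 3-methylbutanoate. The vinyl thiolate may dimerise oxidatively before it is alkylated. The fallback keeps the same ring closure but brings sulfur in on the ketone component, and sets out from 12 and 7. KSC(O)CH3 in acetone should convert 12 into the thioacetate F3. One equivalent of NaOMe in MeOH at −20 °C should cleave the thioester much faster than the oxygen ester and release the mercaptoketone F4 as its sodium thiolate. Adding this to 7 should give keto sulfide 15 by addition–elimination, and K2CO3 then closes it, rejoining the route at 16.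

Step 5 (bromination at the methyl group). Bromine may enter competitively at the internal methylene, a second bromination may occur, and the hydrogen bromide formed may catalyse methanolysis of the ester. The fallback fixes the position of bromine through an alkene and sets out from 9. Commercial pent-4-en-1-ol is acylated with 9 (pyridine, CH2Cl2) to pent-4-en-1-yl 3-methylbutanoate F5. N-bromosuccinimide in wet DMSO should give the bromohydrin 5-bromo-4-hydroxypentyl 3-methylbutanoate F6 with bromine on the terminal carbon. Dess–Martin periodinane should oxidise F6 to the bromoketone, rejoining the route at 12.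

**Further compounds**
F1 | step 7 | 4-[5'-[(tert-butyldiphenylsilyl)oxymethyl]-2,2'-bithiophen-5-yl]-4-(carbamoylhydrazinylidene)butyl 3-methylbutanoate (semicarbazone of 16) | CC(C)CC(=O)OCCCC(=NNC(N)=O)c1ccc(-c2ccc(CO[Si](c3ccccc3)(c3ccccc3)C(C)(C)C)s2)s1
F2 | step 7 | 2-[4-[5'-[(tert-butyldiphenylsilyl)oxymethyl]-2,2'-bithiophen-5-yl]-1,2,3-selenadiazol-5-yl]ethyl 3-methylbutanoate | CC(C)CC(=O)OCCc1[se]nnc1-c1ccc(-c2ccc(CO[Si](c3ccccc3)(c3ccccc3)C(C)(C)C)s2)s1
F3 | step 6 | S-[5-(3-methylbutanoyloxy)-2-oxopentyl] ethanethioate | CC(C)CC(=O)OCCCC(=O)CSC(C)=O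
F4 | step 6 | 4-oxo-5-sulfanylpentyl 3-methylbutanoate | CC(C)CC(=O)OCCCC(=O)CS
F5 | step 5 | pent-4-en-1-yl 3-methylbutanoate | CC(C)CC(=O)OCCCC=C
F6 | step 5 | 5-bromo-4-hydroxypentyl 3-methylbutanoate (racemic) | CC(C)CC(=O)OCCCC(O)CBr
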